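**Retrosynthetic overview**
1. Palstatin ⇒ global O‑debenzylation of a tri‑O‑benzyl flavone. The pyranone ring is formed last, by cyclodehydration of a 1,3‑diketone made by Claisen condensation of a benzodioxane methyl ester with phloroacetophenone dibenzyl ether.
2. trans‑Benzodioxane ring ⇒ stereoretentive intramolecular Pd‑catalysed aryl C–O coupling of an o‑bromoaryl ether alcohol. The Br/OH pattern of methyl 5‑bromovanillate fixes the regiochemistry, so no oxidative phenol coupling or Mitsunobu step is needed.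
3. Both stereocentres ⇒ one catalytic step: Ru‑catalysed asymmetric transfer hydrogenation with dynamic kinetic resolution (ATH‑DKR) of a racemic α‑aryloxy‑β‑keto ester.
4. Keto ester ⇒ SN2 of the bromovanillate phenoxide on an α‑chloro‑β‑keto ester derived from acetosyringone and diethyl carbonate.
5. Ring order: dioxane ring (step 8), then pyranone ring (step 11).

Assumption: methyl 3‑bromo‑4‑hydroxy‑5‑methoxybenzoate is treated as a catalogue compound (otherwise one extra step, Br2/AcOH on methyl vanillate). The sense of induction in step 5 is predicted from the Noyori–Ikariya model; if it is found reversed, the (R,R)‑catalyst is used.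

**Route**

Step 1
Reactants: 1, 4'‑hydroxy‑3',5'‑dimethoxyacetophenone (acetosyringone)
Product: 2, 4'‑(benzyloxy)‑3',5'‑dimethoxyacetophenone
Conditions: BnBr, K2CO3, DMF, 60 °C
Reagents that add atoms: benzyl bromide, BrCc1ccccc1
Why: Williamson ether synthesis on the only acidic OH; the benzyl group masks the syringyl phenol until the final hydrogenolysis.

Step 2
Reactants: 2; 3, diethyl carbonate
Product: 4, ethyl 3‑[4‑(benzyloxy)‑3,5‑dimethoxyphenyl]‑3‑oxopropanoate
Conditions: NaH (2.5 equiv), (EtO)2CO, toluene, reflux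
Reagents that add atoms: diethyl carbonate (compound 3), CCOC(=O)OCC
Why: Crossed Claisen C‑acylation of the methyl ketone enolate, driven by irreversible deprotonation of the β‑keto ester product; the new ester carbon becomes the CH2OH carbon of the target.

Step 3
Reactants: 4
Product: 5, ethyl 2‑chloro‑3‑[4‑(benzyloxy)‑3,5‑dimethoxyphenyl]‑3‑oxopropanoate (racemic)
Conditions: SO2Cl2 (1.05 equiv), CH2Cl2, 0 °C
Reagents that add atoms: sulfuryl chloride, O=S(=O)(Cl)Cl
Why: Electrophilic α‑chlorination of the β‑keto ester enol, which is far more nucleophilic than the acyl‑deactivated arene.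

Step 4
Reactants: 5; 6, methyl 3‑bromo‑4‑hydroxy‑5‑methoxybenzoate
Product: 7, ethyl 3‑[4‑(benzyloxy)‑3,5‑dimethoxyphenyl]‑2‑[2‑bromo‑6‑methoxy‑4‑(methoxycarbonyl)phenoxy]‑3‑oxopropanoate (racemic)
Conditions: K2CO3, acetone, 50 °C
Reagents that add atoms: none (both partners are numbered reactants)
Why: SN2 O‑alkylation of the acidic phenoxide by the doubly activated α‑chloride; it forms the 4'‑O–Cβ bond and places Br exactly where the second C–O bond is needed, and the phenol has no free ortho/para position for side reactions.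

Step 5
Reactants: 7
Product: 8, ethyl (2S,3R)‑3‑[4‑(benzyloxy)‑3,5‑dimethoxyphenyl]‑2‑[2‑bromo‑6‑methoxy‑4‑(methoxycarbonyl)phenoxy]‑3‑hydroxypropanoate (syn/threo)
Conditions: RuCl(p‑cymene)[(S,S)‑TsDPEN] (2 mol%), HCO2H/Et3N (5:2), CH2Cl2, 35 °C
Reagents that add atoms: none (formic acid delivers only H)
Why: Noyori–Ikariya ATH with DKR: the α‑aryloxy‑β‑keto ester racemises rapidly through its enol while the (S,S)‑Ru hydride reduces one enantiomer, setting C3 as R by catalyst control (same face as acetophenone → (S)‑1‑phenylethanol, with a CIP priority switch) and C2 as S by syn‑selective DKR, as known for α‑alkoxy‑β‑keto esters; aryl bromide, aryl ester and benzyl ether are inert.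

Step 6
Reactants: 8
Product: 9, methyl 4‑{[(1R,2R)‑1‑[4‑(benzyloxy)‑3,5‑dimethoxyphenyl]‑1,3‑dihydroxypropan‑2‑yl]oxy}‑3‑bromo‑5‑methoxybenzoate
Conditions: LiBH4, THF, 0 °C
Reagents that add atoms: none
Why: Chemoselective hydride reduction of the α‑aryloxy/β‑hydroxy‑activated aliphatic ester, leaving the electron‑rich aryl methyl ester; done cold and aprotic to avoid α‑epimerisation, and it removes the acidic α‑H before any basic step (the descriptor at C2 changes to R only through CIP priorities).

Step 7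
Reactants: 9
Product: 10, methyl 4‑{[(1R,2R)‑1‑[4‑(benzyloxy)‑3,5‑dimethoxyphenyl]‑3‑[(tert‑butyldimethylsilyl)oxy]‑1‑hydroxypropan‑2‑yl]oxy}‑3‑bromo‑5‑methoxybenzoate
Conditions: TBSCl (1.1 equiv), imidazole, CH2Cl2, 0 °C
Reagents that add atoms: tert‑butyldimethylsilyl chloride, CC(C)(C)[Si](C)(C)Cl
Why: Sterically controlled silylation of the primary over the hindered secondary benzylic OH, leaving only the benzylic OH free for ring closure.

Step 8
Reactants: 10
Product: 11, methyl (2R,3R)‑3‑[4‑(benzyloxy)‑3,5‑dimethoxyphenyl]‑2‑{[(tert‑butyldimethylsilyl)oxy]methyl}‑8‑methoxy‑2,3‑dihydro‑1,4‑benzodioxine‑6‑carboxylate (trans)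
Conditions: Pd(OAc)2 (5 mol%), 2‑(di‑tert‑butylphosphino)‑1,1'‑binaphthyl (6 mol%), Cs2CO3, toluene, 70 °C
Reagents that add atoms: none
Why: Buchwald‑type intramolecular Pd‑catalysed aryl etherification (oxidative addition to ArBr, Pd‑alkoxide formation, C–O reductive elimination) closes the six‑membered ring without touching either stereogenic C–O bond, so the syn‑(1R,2R) precursor gives the trans‑(2R,3R) benzodioxane as a single regioisomer; the bulky ligand favours reductive elimination over β‑hydride elimination.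

Step 9
Reactants: 12, 2',4',6'‑trihydroxyacetophenone
Product: 13, 4',6'‑bis(benzyloxy)‑2'‑hydroxyacetophenone
Conditions: BnBr (2.1 equiv), K2CO3, DMF, rt
Reagents that add atoms: benzyl bromide, BrCc1ccccc1
Why: Williamson etherification selective for the two non‑chelated phenols; one ortho OH stays free because it is hydrogen‑bonded to the carbonyl, and it becomes the pyranone oxygen.

Step 10
Reactants: 11; 13
Product: 14, 1‑[2,4‑bis(benzyloxy)‑6‑hydroxyphenyl]‑3‑[(2R,3R)‑3‑[4‑(benzyloxy)‑3,5‑dimethoxyphenyl]‑2‑{[(tert‑butyldimethylsilyl)oxy]methyl}‑8‑methoxy‑2,3‑dihydro‑1,4‑benzodioxin‑6‑yl]propane‑1,3‑dione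
Conditions: 13 (1.5 equiv), LiHMDS (5 equiv), THF, −78 °C; then 11, −78 → 50 °C
Reagents that add atoms: none
Why: Crossed Claisen condensation of the phenoxide/enolate dianion of 13 with the non‑enolisable aryl methyl ester, driven by deprotonation of the 1,3‑diketone; the benzodioxane stereocentres carry no acidic hydrogens, and TBS and benzyl ethers tolerate the base.

Step 11
Reactants: 14
Product: 15, 5,7‑bis(benzyloxy)‑2‑[(2R,3R)‑3‑[4‑(benzyloxy)‑3,5‑dimethoxyphenyl]‑2‑(hydroxymethyl)‑8‑methoxy‑2,3‑dihydro‑1,4‑benzodioxin‑6‑yl]‑4H‑chromen‑4‑one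
Conditions: p‑TsOH·H2O, toluene/MeOH, 65 °C
Reagents that add atoms: none
Why: Acid‑catalysed cyclodehydration of the o‑hydroxyaryl 1,3‑diketone (6‑exo hemiketal formation, then loss of water) gives the flavone and cleaves the primary TBS ether in the same pot; AcOH is avoided so the primary alcohol is not acetylated, and the benzodioxane with its O‑benzylated aryl group is acid‑stable.

Step 12
Reactants: 15
Product: 16, palstatin, 5,7‑dihydroxy‑2‑[(2R,3R)‑3‑(4‑hydroxy‑3,5‑dimethoxyphenyl)‑2‑(hydroxymethyl)‑8‑methoxy‑2,3‑dihydro‑1,4‑benzodioxin‑6‑yl]‑4H‑chromen‑4‑one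
Conditions: H2 (1 atm), 10% Pd/C, THF/MeOH, rt, stopped at full conversion
Reagents that add atoms: none
Why: Catalytic hydrogenolysis removes all three aryl benzyl ethers under conditions where the flavone C2=C3 bond and the cyclic benzodioxane C–O bonds are reduced only slowly, and no stereocentre is affected.

**Compound list**
1 | 4'‑hydroxy‑3',5'‑dimethoxyacetophenone (acetosyringone) | CC(=O)c1cc(OC)c(O)c(OC)c1 | starting material
2 | 4'‑(benzyloxy)‑3',5'‑dimethoxyacetophenone | CC(=O)c1cc(OC)c(OCc2ccccc2)c(OC)c1 | intermediate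
3 | diethyl carbonate | CCOC(=O)OCC | starting material
4 | ethyl 3‑[4‑(benzyloxy)‑3,5‑dimethoxyphenyl]‑3‑oxopropanoate | CCOC(=O)CC(=O)c1cc(OC)c(OCc2ccccc2)c(OC)c1 | intermediate
5 | ethyl 2‑chloro‑3‑[4‑(benzyloxy)‑3,5‑dimethoxyphenyl]‑3‑oxopropanoate (racemic) | CCOC(=O)C(Cl)C(=O)c1cc(OC)c(OCc2ccccc2)c(OC)c1 | intermediate
6 | methyl 3‑bromo‑4‑hydroxy‑5‑methoxybenzoate | COC(=O)c1cc(Br)c(O)c(OC)c1 | starting material
7 | racemic α‑aryloxy‑β‑keto ester | CCOC(=O)C(Oc1c(Br)cc(C(=O)OC)cc1OC)C(=O)c1cc(OC)c(OCc2ccccc2)c(OC)c1 | intermediate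
8 | (2S,3R)‑syn α‑aryloxy‑β‑hydroxy ester | CCOC(=O)[C@@H](Oc1c(Br)cc(C(=O)OC)cc1OC)[C@H](O)c1cc(OC)c(OCc2ccccc2)c(OC)c1 | intermediate
9 | (1R,2R)‑diol | OC[C@@H](Oc1c(Br)cc(C(=O)OC)cc1OC)[C@H](O)c1cc(OC)c(OCc2ccccc2)c(OC)c1 | intermediate
10 | (1R,2R)‑primary TBS ether | CC(C)(C)[Si](C)(C)OC[C@@H](Oc1c(Br)cc(C(=O)OC)cc1OC)[C@H](O)c1cc(OC)c(OCc2ccccc2)c(OC)c1 | intermediate
11 | (2R,3R)‑trans‑benzodioxane methyl ester | CC(C)(C)[Si](C)(C)OC[C@H]1Oc2c(OC)cc(C(=O)OC)cc2O[C@@H]1c1cc(OC)c(OCc2ccccc2)c(OC)c1 | intermediate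
12 | 2',4',6'‑trihydroxyacetophenone | CC(=O)c1c(O)cc(O)cc1O | starting material
13 | 4',6'‑bis(benzyloxy)‑2'‑hydroxyacetophenone | CC(=O)c1c(O)cc(OCc2ccccc2)cc1OCc1ccccc1 | intermediate
14 | 1,3‑diketone | CC(C)(C)[Si](C)(C)OC[C@H]1Oc2c(OC)cc(C(=O)CC(=O)c3c(O)cc(OCc4ccccc4)cc3OCc3ccccc3)cc2O[C@@H]1c1cc(OC)c(OCc2ccccc2)c(OC)c1 | intermediate
15 | tri‑O‑benzyl palstatin | OC[C@H]1Oc2c(OC)cc(-c3cc(=O)c4c(OCc5ccccc5)cc(OCc5ccccc5)cc4o3)cc2O[C@@H]1c1cc(OC)c(OCc2ccccc2)c(OC)c1 | intermediate
16 | palstatin | OC[C@H]1Oc2c(OC)cc(-c3cc(=O)c4c(O)cc(O)cc4o3)cc2O[C@@H]1c1cc(OC)c(O)c(OC)c1 | target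

**Totals**
Total steps: 12. Longest linear sequence: 11 (steps 1–8 and 10–12, from acetosyringone).

**Three steps most likely to fail, with fallbacks**
1. Step 5 (ATH‑DKR). The bulky 2,6‑disubstituted aryloxy group may erode the syn dr or ee. Fallback: Evans syn‑glycolate aldol. The aryloxyacetic acid made from 6 is attached to (S)‑4‑benzyl‑2‑oxazolidinone; its Bu2BOTf/Et3N boron enolate is added to 4‑(benzyloxy)‑3,5‑dimethoxybenzaldehyde to give the (2S,3R)‑syn aldol, and LiBH4 cleavage rejoins the route at diol 9.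
2. Step 8 (Pd C–O ring closure). The risks are β‑hydride elimination to the ketone with hydrodebromination, or silyl or aryl migration under base. Fallback: replace 6 with methyl 3,4‑dihydroxy‑5‑methoxybenzoate, alkylated selectively at the 4‑OH, and carry it through steps 5–7. The ring is then closed by acid‑promoted benzylic substitution (TFA or BF3·OEt2), where the free 3‑OH traps the syringyl benzylic cation (quinone‑methide type). This gives the trans ring under thermodynamic control, relayed from the C2 centre set in the DKR.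
3. Step 10 (Claisen with an electron‑rich, hindered methyl ester). Conversion may be low. Fallback: switch to an aldehyde‑based flavone synthesis. Ester 11 is converted to the aldehyde (DIBAL, then MnO2), condensed with 13 (Claisen–Schmidt, KOH/EtOH) to the 2'‑hydroxychalcone, and cyclised oxidatively (I2/DMSO) to the TBS ether of 15.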